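## The problem

The target is a 2-aryl-4H-chromen-4-one in which ring A (C5–C8) is fused to the pyranone ring C and ring B sits on C2. Five oxygens on three rings must end in four different states: sulfated at O3 and O7, free at O5 and O3', methylated at O4'. There is no stereocentre, so the difficulty is regiochemical and lies in telling the oxygens apart. Sulfate monoesters of phenols and enols are anionic, water-soluble and lost in acid or on heating, so they must go on near the end and only neutral chemistry may follow them. The 5-hydroxyl is hydrogen-bonded to the C4 carbonyl group and is the least nucleophilic hydroxyl of a flavonol, whereas the 3'-hydroxyl would compete with O7 and must be masked by a group that leaves without acid. The C3 oxygen is best carried from the start, because late hydroxylation of C3 in chalcones bearing a 6'-oxygen (Algar–Flynn–Oyamada reaction) tends to give aurones. The opening for the key step is in ring A: C8a (bearing O1) and C4a (bearing the C4 acyl carbon) are neighbours, and C4a is flanked on its other side by the C5 oxygen. This ortho oxygen/acyl pair beside an alkoxy group is what a 3-alkoxybenzyne delivers when it inserts into the C–O bond of a carboxylic acid.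

## Retrosynthesis

Target 21 to benzyl ether 20. The benzyl–O3' bond is cut. The one group that must be removed after sulfation has to leave under neutral, non-hydrolytic conditions, which points to hydrogenolysis. An acetal would need acid, and a silyl ether would not survive the fluoride of the key step. The forward step must leave the sulfate esters, the methyl ether and the C2=C3 bond alone.

Benzyl ether 20 to triol 19. The two O–S bonds at O3 and O7 are cut. Placing sulfation second to last keeps the polar, fragile esters out of all carbon–carbon chemistry. The chelated 5-hydroxyl needs no protection, so O3, O5 and O7 can carry one kind of protecting group and be unmasked together. The forward reaction must sulfate the acidic 7-hydroxyl and the enolic 3-hydroxyl and spare the 5-hydroxyl.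

Triol 19 to chalcone 17 through flavone 18. The three methoxymethyl (MOM) groups are put back, the O1–C2 bond is cut and two hydrogens are returned. An oxidative cyclisation of a 2'-hydroxychalcone that already carries the C3 oxygen avoids any later hydroxylation at C3. Chalcone 17 holds every carbon and every oxygen of the flavonol. Only its 2'-hydroxyl is free, so ring closure can go one way only.

Chalcone 17 to silyl triflate 7 and acid 15 (key disconnection). The O1–C8a and C4–C4a bonds are cut together. The neighbouring cuts are less attractive for three reasons:
- Friedel–Crafts acylation of a phloroglucinol ether needs Lewis acids that the acetals and the enol acetal would not survive.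
- Claisen–Schmidt condensation needs an ω-alkoxy-2-hydroxyacetophenone whose preparation costs more steps.
- Both need one of three equivalent phloroglucinol oxygens to be freed selectively.

Here the differentiation comes for nothing: O1 arrives from the carboxylic acid, and the aryne from 7 brings only the O5 and O7 acetals. The precursors are a storable ortho-silylaryl triflate and a crystalline acid. The forward reaction must add the carboxylate to the aryne carbon remote from the alkoxy group and then transfer the acyl group faster than the aryl anion is protonated.

Acid 15 to ester 14, aldol 12, and then glycolate ether 9 plus aldehyde 10. The ester C–O bond and then the Cα=Cβ bond are cut (aldol addition and elimination). Ether 9 comes from methyl glycolate 8 by O-alkylation. The enol oxygen is an acetal so that it leaves with the ring A acetals in one acid treatment. The benzyl ether of 10 is the group reserved for the last step.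

Silyl triflate 7 to phenol 6, silyl carbamate 5, carbamate 3, bis-ether 2 and phloroglucinol 1. The cuts are S–O, then the carbamate C–O, then C–Si, then the carbamate again and the two acetals. The silicon is placed by directed ortho-metalation. The carbamate is the strongest director on the ring and steers lithiation to the carbon between itself and a MOM-oxy group, which is the substitution pattern a 3-alkoxybenzyne precursor needs. The only statistical step is the first, on the cheapest material of the route.

## Roads not taken

Alternative 1: Ring A is taken apart at C5–C6, C7–C8 and C4a–C5, leaving a 2-aryl-3-benzyloxy-4-pyranone that carries a diazoacetyl group on the carbon destined to be C8a (diazo ketone A2).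
- Forward key step: irradiation of A2 triggers a Wolff rearrangement to a pyranonyl ketene, which adds benzyloxyethyne A3 in a [2+2] reaction. Heating opens the cyclobutenone, and the dienylketene closes onto the pyranone double bond (six-electron electrocyclisation) and tautomerises to the 5-hydroxy-7-benzyloxyflavone A1.
- Merits: the ketene/ynol ether polarity fixes the regiochemistry. A1 is born with O5 free and O7 and O3 as benzyl ethers. A silyl ether on O3' would allow a final fluoride deprotection with no hydrogenation risk.
- Weak points: A2 needs a long preparation (arylation of the pyranone next to the ring oxygen, oxidation of a side chain to the acid, diazo ketone formation). A3 is a thermally labile ynol ether. The cascade must engage a double bond that is part of a vinylogous ester. Photochemistry scales poorly.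
- Comparison: its end-game is at least as clean as the chosen one, and it does not rely on regioselective attack on an aryne. Against this the chosen plan sets two building blocks of five and four steps from commodity chemicals, and no photochemical or diazo chemistry.

Alternative 2: The C3–C4 bond is cut, giving dialdehyde A5, in which a salicylaldehyde oxygen carries the aryl(formyl)methyl unit.
- Forward key step: a triazolium-derived carbene converts the aromatic aldehyde into its acyl anion equivalent, which adds to the aliphatic aldehyde (6-exo closure of ring C) to give the racemic trans-dihydroflavonol A4.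
- Merits: the step is catalytic, runs near room temperature and delivers the C3 oxygen as a free hydroxyl.
- Weak points: A5 contains an α-aryl-α-aryloxy aldehyde, which enolises and self-condenses readily and can act as the donor itself. Two stereocentres are made only to be destroyed by a later dehydrogenation. A5 requires selective handling of two aldehyde groups.
- Comparison: the key step is milder than the aryne insertion at 125 °C, and that advantage is real. The chosen plan offers robust, storable precursors and an open-chain product that already has the flavonol oxidation pattern apart from one dehydrogenative closure.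

Alternative 3: The C2–C3 and O1–C8a bonds are cut, leading to trifluorophenyl ketone A7 and the ring B acid chloride A8.
- Forward key step: the lithium enolate of A7 is C-acylated by A8, and the diketone enolate oxygen displaces an ortho fluoride to close ring C as the difluoroflavone A6.
- Merits: two bonds and the ring form in one flask, by chemistry (enolate acylation, then SNAr activated by an ortho carbonyl group) that is probably more dependable than the aryne insertion.
- Weak points: ring A arrives with fluorine at C5 and C7. Two further SNAr reactions with an oxygen nucleophile are needed, on a chromone whose C2 is itself open to alkoxide attack. The nucleophile must later be removable without touching the 3'-benzyl ether, so benzyl alcohol cannot be used.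
- Comparison: the chosen plan has the less certain key step but puts all seven oxygens in place by compound 17 and needs no late carbon–fluorine to carbon–oxygen exchange.

Key step: step 10

## Assumptions

- The sulfate monoesters 20 and 21 would be formed, purified and stored as sodium salts. Names and SMILES show the neutral bis(hydrogen sulfate), the form in which the target is drawn; it is released from the salt by a cold pass through a sulfonic acid resin in its acid form.
- Aldehyde 10 is taken as a catalogue compound (it is the O-benzyl ether of isovanillin, one benzylation away).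

## Route

Step 1
Reactants: 1 phloroglucinol
Product: 2 3,5-bis(methoxymethoxy)phenol
Conditions: MOMCl (2.0 equiv), i-Pr2NEt, DMF, 0 °C to rt; chromatography
Reagents that add atoms: chloromethyl methyl ether, COCCl
Why: O-Alkylation of the phenoxide with an α-chloro ether; with two equivalents the bis-ether should be the main part of a statistical mixture and is separated from the mono- and tris-ethers, which can be recycled.

Step 2
Reactants: 2 3,5-bis(methoxymethoxy)phenol
Product: 3 3,5-bis(methoxymethoxy)phenyl N,N-diethylcarbamate
Conditions: NaH, THF, 0 °C; ClCONEt2, rt
Reagents that add atoms: N,N-diethylcarbamoyl chloride, CCN(CC)C(Cl)=O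
Why: O-Carbamoylation of the sodium phenoxide; the diethylcarbamate has no N–H and is the strongest oxygen-based director for the lithiation that follows.

Step 3
Reactants: 3 3,5-bis(methoxymethoxy)phenyl N,N-diethylcarbamate
Product: 5 3,5-bis(methoxymethoxy)-2-(trimethylsilyl)phenyl N,N-diethylcarbamate, via ortho-lithiated carbamate 4 (not isolated)
Conditions: s-BuLi, TMEDA, THF, −78 °C; TMSCl, −78 °C to rt
Reagents that add atoms: chlorotrimethylsilane, C[Si](C)(C)Cl
Why: Directed ortho-metalation: the carbamate carbonyl group and the neighbouring acetal oxygen cooperate to deliver the base to C2 between them, in preference to C4, which is flanked only by the two weaker MOM-oxy directors; silylation at −78 °C should intercept 4 before an anionic ortho-Fries shift of the carbamoyl group sets in.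

Step 4
Reactants: 5 3,5-bis(methoxymethoxy)-2-(trimethylsilyl)phenyl N,N-diethylcarbamate
Product: 6 3,5-bis(methoxymethoxy)-2-(trimethylsilyl)phenol
Conditions: LiAlH4, THF, 0 to 50 °C; aq. potassium sodium tartrate work-up
Reagents that add atoms: none
Why: Reductive cleavage of an aryl carbamate: hydride adds to the carbonyl group, the phenoxide is expelled and the formamide left behind is reduced to the amine; the aprotic, non-acidic medium should leave the aryl–silicon bond and the acetals intact.

Step 5
Reactants: 6 3,5-bis(methoxymethoxy)-2-(trimethylsilyl)phenol
Product: 7 3,5-bis(methoxymethoxy)-2-(trimethylsilyl)phenyl trifluoromethanesulfonate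
Conditions: PhNTf2, Cs2CO3, MeCN, rt
Reagents that add atoms: N-phenylbis(trifluoromethanesulfonimide), O=S(=O)(N(c1ccccc1)S(=O)(=O)C(F)(F)F)C(F)(F)F
Why: O-Triflation of the cesium phenoxide with a mild triflyl donor, the usual last step towards ortho-silylaryl triflates; no acid is formed, so the acetals and the acid-sensitive aryl–silicon bond of this electron-rich ring should be safe.

Step 6
Reactants: 8 methyl glycolate
Product: 9 methyl 2-(methoxymethoxy)acetate
Conditions: MOMCl, i-Pr2NEt, CH2Cl2, 0 °C to rt
Reagents that add atoms: chloromethyl methyl ether, COCCl
Why: O-Alkylation of the primary alcohol to the mixed acetal under amine base; the ester is untouched.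

Step 7
Reactants: 9 methyl 2-(methoxymethoxy)acetate; 10 3-(benzyloxy)-4-methoxybenzaldehyde
Product: 12 methyl 3-[3-(benzyloxy)-4-methoxyphenyl]-3-hydroxy-2-(methoxymethoxy)propanoate (racemic syn/anti mixture), via lithium ester enolate 11 (not isolated)
Conditions: LiN(i-Pr)2, THF, −78 °C; then 10, −78 °C; aq. NH4Cl
Reagents that add atoms: none
Why: Aldol addition of a lithium ester enolate to a non-enolisable aromatic aldehyde; the two new stereocentres form without control, which does not matter because both are removed in step 8.

Step 8
Reactants: 12 methyl 3-[3-(benzyloxy)-4-methoxyphenyl]-3-hydroxy-2-(methoxymethoxy)propanoate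
Product: 14 methyl (Z)-3-[3-(benzyloxy)-4-methoxyphenyl]-2-(methoxymethoxy)prop-2-enoate, via secondary mesylate 13 (not isolated)
Conditions: MsCl, Et3N, CH2Cl2, 0 °C; then DBU, rt
Reagents that add atoms: none
Why: Mesylation followed by E1cB elimination completes the aldol condensation; both diastereomers converge through the ester enolate on the conjugated alkene, and the Z isomer (aryl trans to the ester) is the thermodynamically favoured one; the geometry is erased in step 11 in any case.

Step 9
Reactants: 14 methyl (Z)-3-[3-(benzyloxy)-4-methoxyphenyl]-2-(methoxymethoxy)prop-2-enoate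
Product: 15 (Z)-3-[3-(benzyloxy)-4-methoxyphenyl]-2-(methoxymethoxy)prop-2-enoic acid
Conditions: LiOH, THF/MeOH/H2O, rt; cold 1 M HCl to pH 4
Reagents that add atoms: lithium hydroxide, [Li+].[OH-]
Why: Saponification of the methyl ester; the enol acetal is stable to hydroxide, and the acidification is kept cold and no lower than pH 4 so that it is not hydrolysed to the arylpyruvic acid.

Step 10
Reactants: 15 (Z)-3-[3-(benzyloxy)-4-methoxyphenyl]-2-(methoxymethoxy)prop-2-enoic acid; 7 3,5-bis(methoxymethoxy)-2-(trimethylsilyl)phenyl trifluoromethanesulfonate
Product: 17 (Z)-3-[3-(benzyloxy)-4-methoxyphenyl]-1-[2-hydroxy-4,6-bis(methoxymethoxy)phenyl]-2-(methoxymethoxy)prop-2-en-1-one, via 3,5-bis(methoxymethoxy)benzyne 16 (not isolated)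
Conditions: CsF (4 equiv), 7 (1.5 equiv), THF, 125 °C, sealed tube; aq. NH4Cl
Reagents that add atoms: none
Why: Fluoride first turns 15 into its cesium carboxylate and then, by attack at silicon with loss of triflate, releases aryne 16 slowly. The carboxylate oxygen should add to the aryne carbon remote from the neighbouring MOM-oxy group (the former C–OTf carbon, C8a of the flavonol), leaving the aryl anion at C4a, where the inductive pull of the adjacent C5 oxygen stabilises it; this is the normal regiochemistry of 3-alkoxybenzynes and the C7 acetal does not oppose it. The aryl anion then attacks the carbonyl group of the aryl ester just formed through a four-membered transition state, and the resulting alkoxide opens to the ortho-acyl phenoxide, so that O1–C8a and C4–C4a are made in one operation. The closest known reaction is the insertion of arynes into the C–O bond of aryl, alkyl and cinnamic carboxylic acids under these conditions, formally an aryne-mediated Fries-type acyl shift; the α-alkoxycinnamic acid is a new substrate for a known reaction type. No ring is closed and no stereocentre is formed, and the Z alkene is carried through. The step needs acyl transfer to outrun protonation of the aryl anion, which the high temperature, the aprotic medium and the slow aryne release favour. The acid has no enolisable hydrogen, its carboxylate is the only good nucleophile present, and the donor–acceptor alkene is a poor partner for ene or [2+2] reactions of the aryne. Any phenoxide that adds to the enone in the flask gives the flavanone F4 listed below, which step 11 oxidises to the same flavone.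

Step 11
Reactants: 17 (Z)-3-[3-(benzyloxy)-4-methoxyphenyl]-1-[2-hydroxy-4,6-bis(methoxymethoxy)phenyl]-2-(methoxymethoxy)prop-2-en-1-one
Product: 19 2-[3-(benzyloxy)-4-methoxyphenyl]-3,5,7-trihydroxy-4H-chromen-4-one, via tris(methoxymethyl) flavone 18 (not isolated)
Conditions: I2 (10 mol %), DMSO, 120 °C; aq. Na2S2O3 work-up; then HCl, MeOH/THF, 50 °C
Reagents that add atoms: none
Why: Iodine-catalysed oxidative cyclisation of a 2'-hydroxychalcone in DMSO: the 2'-hydroxyl closes onto C2 (6-endo oxa-Michael addition), the 3-alkoxyflavanone is iodinated at C3 through its enol and loses HI, and DMSO reoxidises HI to I2, the way α-alkoxychalcones give 3-alkoxyflavones. Acetals lost to traces of HI after ring closure do not matter, because methanolic HCl then removes all three (benzyl and methyl ethers are stable) and funnels the crude mixture to the single triol 19.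

Step 12
Reactants: 19 2-[3-(benzyloxy)-4-methoxyphenyl]-3,5,7-trihydroxy-4H-chromen-4-one
Product: 20 2-[3-(benzyloxy)-4-methoxyphenyl]-5-hydroxy-4-oxo-4H-chromene-3,7-diyl bis(hydrogen sulfate)
Conditions: SO3·pyridine (6 equiv), pyridine/DMF, 50 °C; aq. NaHCO3 to pH 8; reversed-phase or size-exclusion chromatography
Reagents that add atoms: sulfur trioxide–pyridine complex, [O-]S(=O)(=O)[n+]1ccccc1
Why: O-Sulfation with a sulfur trioxide–amine complex: the acidic 7-hydroxyl and the enolic 3-hydroxyl should react, the 5-hydroxyl is held by its hydrogen bond to the C4 carbonyl group and is the least reactive hydroxyl of a flavonol, and O3' is blocked as the benzyl ether; isolation as the disodium salt at pH 8 avoids acid-catalysed loss of the esters.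

Step 13
Reactants: 20 2-[3-(benzyloxy)-4-methoxyphenyl]-5-hydroxy-4-oxo-4H-chromene-3,7-diyl bis(hydrogen sulfate)
Product: 21 5-hydroxy-2-(3-hydroxy-4-methoxyphenyl)-4-oxo-4H-chromene-3,7-diyl bis(hydrogen sulfate)
Conditions: H2 (1 atm), 10% Pd/C, MeOH/H2O, rt, on the disodium salt; filtration, lyophilisation
Reagents that add atoms: none
Why: Hydrogenolysis of a benzyl aryl ether over palladium in neutral solution, conditions under which aryl sulfate salts, the methyl ether and the chromone double bond should be inert; this is why the one group removed after sulfation was chosen as benzyl.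

## Compound list

1 | phloroglucinol | Oc1cc(O)cc(O)c1 | starting material
2 | 3,5-bis(methoxymethoxy)phenol | COCOc1cc(O)cc(OCOC)c1 | intermediate
3 | 3,5-bis(methoxymethoxy)phenyl N,N-diethylcarbamate | CCN(CC)C(=O)Oc1cc(OCOC)cc(OCOC)c1 | intermediate
4 | 2-lithio-3,5-bis(methoxymethoxy)phenyl N,N-diethylcarbamate | CCN(CC)C(=O)Oc1cc(OCOC)cc(OCOC)c1[Li] | intermediate
5 | 3,5-bis(methoxymethoxy)-2-(trimethylsilyl)phenyl N,N-diethylcarbamate | CCN(CC)C(=O)Oc1cc(OCOC)cc(OCOC)c1[Si](C)(C)C | intermediate
6 | 3,5-bis(methoxymethoxy)-2-(trimethylsilyl)phenol | COCOc1cc(O)c([Si](C)(C)C)c(OCOC)c1 | intermediate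
7 | 3,5-bis(methoxymethoxy)-2-(trimethylsilyl)phenyl trifluoromethanesulfonate | C[Si](C)(C)c1c(OCOC)cc(OCOC)cc1OS(=O)(=O)C(F)(F)F | intermediate
8 | methyl glycolate | COC(=O)CO | starting material
9 | methyl 2-(methoxymethoxy)acetate | COCOCC(=O)OC | intermediate
10 | 3-(benzyloxy)-4-methoxybenzaldehyde | COc1ccc(C=O)cc1OCc1ccccc1 | starting material
11 | lithium 1-methoxy-2-(methoxymethoxy)ethen-1-olate (lithium enolate of 9) | COCOC=C(OC)O[Li] | intermediate
12 | methyl 3-[3-(benzyloxy)-4-methoxyphenyl]-3-hydroxy-2-(methoxymethoxy)propanoate (racemic, syn/anti mixture) | COCOC(C(=O)OC)C(O)c1ccc(OC)c(OCc2ccccc2)c1 | intermediate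
13 | methyl 3-[3-(benzyloxy)-4-methoxyphenyl]-2-(methoxymethoxy)-3-[(methylsulfonyl)oxy]propanoate (racemic, diastereomer mixture) | COCOC(C(=O)OC)C(OS(C)(=O)=O)c1ccc(OC)c(OCc2ccccc2)c1 | intermediate
14 | methyl (Z)-3-[3-(benzyloxy)-4-methoxyphenyl]-2-(methoxymethoxy)prop-2-enoate | COC(=O)/C(OCOC)=C/c1ccc(OC)c(OCc2ccccc2)c1 | intermediate
15 | (Z)-3-[3-(benzyloxy)-4-methoxyphenyl]-2-(methoxymethoxy)prop-2-enoic acid | OC(=O)/C(OCOC)=C/c1ccc(OC)c(OCc2ccccc2)c1 | intermediate
16 | 3,5-bis(methoxymethoxy)benzyne | COCOC1=CC(OCOC)=CC#C1 | intermediate
17 | (Z)-3-[3-(benzyloxy)-4-methoxyphenyl]-1-[2-hydroxy-4,6-bis(methoxymethoxy)phenyl]-2-(methoxymethoxy)prop-2-en-1-one | COCOc1cc(O)c(C(=O)/C(OCOC)=C/c2ccc(OC)c(OCc3ccccc3)c2)c(OCOC)c1 | intermediate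
18 | 2-[3-(benzyloxy)-4-methoxyphenyl]-3,5,7-tris(methoxymethoxy)-4H-chromen-4-one | COCOc1cc(OCOC)c2c(c1)oc(-c1ccc(OC)c(OCc3ccccc3)c1)c(OCOC)c2=O | intermediate
19 | 2-[3-(benzyloxy)-4-methoxyphenyl]-3,5,7-trihydroxy-4H-chromen-4-one | COc1ccc(-c2oc3cc(O)cc(O)c3c(=O)c2O)cc1OCc1ccccc1 | intermediate
20 | 2-[3-(benzyloxy)-4-methoxyphenyl]-5-hydroxy-4-oxo-4H-chromene-3,7-diyl bis(hydrogen sulfate) | COc1ccc(-c2oc3cc(OS(=O)(=O)O)cc(O)c3c(=O)c2OS(=O)(=O)O)cc1OCc1ccccc1 | intermediate
21 | 5-hydroxy-2-(3-hydroxy-4-methoxyphenyl)-4-oxo-4H-chromene-3,7-diyl bis(hydrogen sulfate) (CNP0574123.0) | COc1ccc(-c2oc3cc(OS(=O)(=O)O)cc(O)c3c(=O)c2OS(=O)(=O)O)cc1O | target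

## Step count and weak points

Total: 13 steps. Longest linear sequence: 9 steps (steps 1–5 and 10–13, from phloroglucinol 1). The acid branch is 4 steps (steps 6–9).

Step 10 (key step). The most likely failure is protonation of the aryl anion by bifluoride or unreacted acid before the acyl shift, which stops the sequence at the aryl ester. A second risk is consumption of the aryne by the product phenoxide. Regiochemical leakage at the aryne is less likely. Fallback: the same two bonds are made in separate operations. It sets out from phenol 2 and acid 15. Bromination of 2 ortho to the free hydroxyl (NBS, CH2Cl2, −78 °C) gives 2-bromo-3,5-bis(methoxymethoxy)phenol F1. Carbodiimide esterification with 15 gives the 2-bromoaryl ester F2. Bromine–lithium exchange (n-BuLi, THF, −100 °C) then triggers the anionic Fries shift of the acyl group to the lithiated carbon. The fallback returns to the route at chalcone 17.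

Step 3. Lithiation may occur at C4 between the two MOM-oxy groups, or the carbamoyl group may migrate to the lithiated carbon before the silyl chloride arrives. Fallback: an electrophilic route with a different regiochemical control element. It sets out from phenol 2. Bromination gives 2-bromo-3,5-bis(methoxymethoxy)phenol F1, and O-silylation with hexamethyldisilazane gives [2-bromo-3,5-bis(methoxymethoxy)phenoxy]trimethylsilane F3. Bromine–lithium exchange (n-BuLi, THF, −78 °C) then induces the retro-Brook shift of silicon from oxygen to carbon. Aqueous work-up returns to the route at silyl phenol 6.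

Step 11. The enol acetal may be lost to HI before the ring closes, diverting material to the 1,2-diketone and its benzofuranone hemiketal. Ring A phenols freed in the flask may be iodinated, and dehydrogenation may stall at the flavanone. Fallback: closure, deprotection and dehydrogenation are separated. It sets out from chalcone 17. NaOAc in refluxing EtOH closes the ring by oxa-Michael addition to trans-2-[3-(benzyloxy)-4-methoxyphenyl]-3,5,7-tris(methoxymethoxy)chroman-4-one F4. Methanolic HCl gives the dihydroflavonol trans-2-[3-(benzyloxy)-4-methoxyphenyl]-3,5,7-trihydroxychroman-4-one F5. F5 is dehydrogenated with I2 and KOAc in AcOH, the classical dihydroflavonol-to-flavonol oxidation. The fallback returns to the route at triol 19.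

Step 12. Sulfation may be incomplete at the hydrogen-bonded 3-hydroxyl, may creep onto the 5-hydroxyl under forcing, or the esters may hydrolyse during isolation of the salt. Fallback: the sulfates are installed as neutral, chromatographable diesters. It sets out from triol 19. 2,2,2-Trichloroethyl chlorosulfate with Et3N and DMAP gives 2-[3-(benzyloxy)-4-methoxyphenyl]-5-hydroxy-4-oxo-4H-chromene-3,7-diyl bis(2,2,2-trichloroethyl) bis(sulfate) F6, which can be purified on silica. Reductive removal of the trichloroethyl groups (Zn, HCO2NH4, MeOH) leaves the benzyl ether untouched. The fallback returns to the route at bis-sulfate 20.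

## Further compounds

F1 | step 10 | 2-bromo-3,5-bis(methoxymethoxy)phenol | COCOc1cc(O)c(Br)c(OCOC)c1
F2 | step 10 | 2-bromo-3,5-bis(methoxymethoxy)phenyl (Z)-3-[3-(benzyloxy)-4-methoxyphenyl]-2-(methoxymethoxy)prop-2-enoate | COCOc1cc(OC(=O)/C(OCOC)=C/c2ccc(OC)c(OCc3ccccc3)c2)c(Br)c(OCOC)c1
F3 | step 3 | [2-bromo-3,5-bis(methoxymethoxy)phenoxy]trimethylsilane | COCOc1cc(O[Si](C)(C)C)c(Br)c(OCOC)c1
F4 | step 11 | trans-2-[3-(benzyloxy)-4-methoxyphenyl]-3,5,7-tris(methoxymethoxy)chroman-4-one (racemic, 2R,3R enantiomer drawn) | COc1ccc(cc1OCc1ccccc1)[C@@H]1[C@@H](OCOC)C(=O)c2c(OCOC)cc(OCOC)cc2O1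
F5 | step 11 | trans-2-[3-(benzyloxy)-4-methoxyphenyl]-3,5,7-trihydroxychroman-4-one (racemic, 2R,3R enantiomer drawn) | COc1ccc(cc1OCc1ccccc1)[C@@H]1[C@@H](O)C(=O)c2c(O)cc(O)cc2O1
F6 | step 12 | 2-[3-(benzyloxy)-4-methoxyphenyl]-5-hydroxy-4-oxo-4H-chromene-3,7-diyl bis(2,2,2-trichloroethyl) bis(sulfate) | COc1ccc(-c2oc3cc(OS(=O)(=O)OCC(Cl)(Cl)Cl)cc(O)c3c(=O)c2OS(=O)(=O)OCC(Cl)(Cl)Cl)cc1OCc1ccccc1
A1 | alternative 1 | 3,7-bis(benzyloxy)-5-hydroxy-2-[4-methoxy-3-(triisopropylsilyloxy)phenyl]-4H-chromen-4-one | O=c1c(OCc2ccccc2)c(-c2ccc(OC)c(O[Si](C(C)C)(C(C)C)C(C)C)c2)oc2cc(OCc3ccccc3)cc(O)c12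
A2 | alternative 1 | 1-{5-(benzyloxy)-6-[4-methoxy-3-(triisopropylsilyloxy)phenyl]-4-oxo-4H-pyran-2-yl}-2-diazoethan-1-one | [N-]=[N+]=CC(=O)c1cc(=O)c(OCc2ccccc2)c(-c2ccc(OC)c(O[Si](C(C)C)(C(C)C)C(C)C)c2)o1
A3 | alternative 1 | benzyloxyethyne | C#COCc1ccccc1
A4 | alternative 2 | trans-2-[3-(benzyloxy)-4-methoxyphenyl]-3-hydroxy-5,7-bis(methoxymethoxy)chroman-4-one (racemic, 2R,3R enantiomer drawn) | COc1ccc(cc1OCc1ccccc1)[C@@H]1[C@@H](O)C(=O)c2c(OCOC)cc(OCOC)cc2O1
A5 | alternative 2 | 2-{1-[3-(benzyloxy)-4-methoxyphenyl]-2-oxoethoxy}-4,6-bis(methoxymethoxy)benzaldehyde (racemic) | COCOc1cc(OCOC)c(C=O)c(OC(C=O)c2ccc(OC)c(OCc3ccccc3)c2)c1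
A6 | alternative 3 | 2-[3-(benzyloxy)-4-methoxyphenyl]-5,7-difluoro-3-(methoxymethoxy)-4H-chromen-4-one | COCOc1c(-c2ccc(OC)c(OCc3ccccc3)c2)oc2cc(F)cc(F)c2c1=O
A7 | alternative 3 | 2-(methoxymethoxy)-1-(2,4,6-trifluorophenyl)ethan-1-one | COCOCC(=O)c1c(F)cc(F)cc1F
A8 | alternative 3 | 3-(benzyloxy)-4-methoxybenzoyl chloride | COc1ccc(C(Cl)=O)cc1OCc1ccccc1
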